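The route rests on the C4′–C5′ single bond of the side chain. The key step exploits that C4′ is the methyl-bearing sp2 carbon of the C3′=C4′ alkene nearest the chroman ring, next to the C5′ methylene. A Zweifel olefination makes this bond. A C36 homoheptaprenyl pinacol boronate and the alkenyllithium from a chroman-bound (Z)-2-iodoalkene form a boronate complex. Iodine then drives C5′ from boron to C4′, and anti elimination follows. One operation joins both halves without a transition metal and inverts the easily made Z-iodide into the E-trisubstituted alkene. C2 of the chroman comes from natural (R)-γ-tocotrienol, and the polyprenyl half from geranylgeraniol and farnesyl bromide.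

Key step: step 12

Assumption: (R)-γ-tocotrienol, (2E,6E,10E)-geranylgeraniol and (2E,6E)-farnesyl bromide are bought as single isomers. Side-chain atoms are numbered C1′, C2′ … outward from chroman C2.

Step 1
Reactants: 1 (2E,6E,10E)-geranylgeraniol
Product: 2 geranylgeranyl acetate
Conditions: Ac2O, pyridine, DMAP (cat.), CH2Cl2, 0 °C → rt
Reagents that add atoms: acetic anhydride, CC(=O)OC(C)=O
Why: DMAP-catalysed O-acylation masks the allylic alcohol so that the allylic oxidation of step 2 can act only at the remote chain end; no stereocentre is formed.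

Step 2
Reactants: 2 geranylgeranyl acetate
Product: 3 (2E,6E,10E,14E)-16-hydroxygeranylgeranyl acetate
Conditions: SeO2 (cat.), t-BuOOH, salicylic acid (cat.), CH2Cl2, 0 °C → rt
Reagents that add atoms: tert-butyl hydroperoxide (oxygen relayed through catalytic SeO2), CC(C)(C)OO
Why: Riley allylic oxidation (ene reaction, then [2,3]-sigmatropic shift) should prefer the least hindered terminal isopropylidene unit and by its mechanism oxidises only the methyl group trans to the chain, which sets the E-configured CH2OH terminus.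

Step 3
Reactants: 3 16-hydroxygeranylgeranyl acetate
Product: 4 (2E,6E,10E,14E)-16-bromogeranylgeranyl acetate
Conditions: CBr4, PPh3, CH2Cl2, −20 → 0 °C
Reagents that add atoms: carbon tetrabromide, BrC(Br)(Br)Br
Why: The Appel reaction replaces the primary allylic hydroxyl by SN2 under neutral conditions, so neither allylic shift nor loss of the acetate is expected.

Step 4
Reactants: 5 (2E,6E)-farnesyl bromide
Product: 6 (2E,6E)-farnesyl phenyl sulfone
Conditions: PhSO2Na, DMF, rt
Reagents that add atoms: sodium benzenesulfinate, [Na+].[O-]S(=O)c1ccccc1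
Why: SN2 S-alkylation of the sulfinate at the primary allylic carbon gives the allylic sulfone with the alkene geometry kept.

Step 5
Reactants: 6 farnesyl phenyl sulfone; 4 16-bromogeranylgeranyl acetate
Product: 8 17-(phenylsulfonyl)heptaprenyl acetate (racemic at C17), via lithiated farnesyl sulfone 7 (not isolated)
Conditions: n-BuLi, THF–DMPU, −78 °C; then 4, −78 → −20 °C
Reagents that add atoms: none
Why: In this Biellmann-type sulfone alkylation the α-sulfonyl allyl anion reacts at its α-carbon with the primary allylic bromide much faster than with the acetate at low temperature; the new sulfone-bearing centre is racemic and is erased in step 6.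

Step 6
Reactants: 8 17-(phenylsulfonyl)heptaprenyl acetate
Product: 10 all-E-heptaprenol, via hydroxy sulfone lithium alkoxide 9 (not isolated)
Conditions: LiBHEt3 (excess), THF, −20 °C; then PdCl2(dppp) (cat.), 0 °C → rt
Reagents that add atoms: none
Why: The hydride first cleaves the acetate to an alkoxide that palladium cannot ionise, and the palladium-catalysed hydride desulfonylation of the allylic sulfone then delivers hydride through a π-allyl complex to the less substituted terminus C17, which keeps the position and E geometry of the C18=C19 alkene.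

Step 7
Reactants: 10 all-E-heptaprenol
Product: 11 all-E-heptaprenyl bromide
Conditions: PBr3, Et2O, 0 °C, dark; used without chromatography
Reagents that add atoms: phosphorus tribromide, BrP(Br)Br
Why: SN2 bromination of a primary polyprenol through its phosphite ester is the standard mild entry to polyprenyl bromides and keeps the alkene geometry.

Step 8
Reactants: 11 all-E-heptaprenyl bromide
Product: 12 homoheptaprenyl pinacol boronate
Conditions: CH2(Bpin)2, NaOt-Bu, THF, 0 °C (premixed); then 11, 0 °C → rt
Reagents that add atoms: bis[(pinacolato)boryl]methane, CC1(C)OB(CB2OC(C)(C)C(C)(C)O2)OC1(C)C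
Why: In this deborylative alkylation of a geminal diboronate, tert-butoxide removes one boryl group and the α-boryl carbanion displaces the primary allylic bromide by SN2, adding the single CH2 (the future C5′) with boron already in place.

Step 9
Reactants: 13 (R)-γ-tocotrienol
Product: 14 (R)-γ-tocotrienol TIPS ether
Conditions: TIPSCl, imidazole, DMF, rt → 40 °C
Reagents that add atoms: chlorotriisopropylsilane, CC(C)[Si](Cl)(C(C)C)C(C)C
Why: Imidazole-promoted silylation masks the oxidisable phenol with a group that should survive ozone, ylide, t-BuLi and brief methoxide; C2 is untouched.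

Step 10
Reactants: 14 (R)-γ-tocotrienol TIPS ether
Product: 15 (S)-3-[2,7,8-trimethyl-6-(triisopropylsilyloxy)chroman-2-yl]propanal
Conditions: O3, CH2Cl2–MeOH, NaHCO3, −78 °C (Sudan Red 7B end-point); Me2S, −78 °C → rt
Reagents that add atoms: ozone, [O-][O+]=O
Why: Exhaustive reductive ozonolysis cleaves the three trisubstituted alkenes, which react far faster than the arene, and leaves C1′–C3′ as the aldehyde; C2 keeps its spatial arrangement and its descriptor becomes S only because the CIP ranks change.

Step 11
Reactants: 15 chromanylpropanal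
Product: 16 (R)-2-[(3Z)-4-iodopent-3-en-1-yl]-2,7,8-trimethyl-6-(triisopropylsilyloxy)chroman
Conditions: EtPPh3I, n-BuLi, THF, rt; I2, −78 °C; NaHMDS, −20 °C; then 15, −78 °C
Reagents that add atoms: ethyltriphenylphosphonium iodide, CC[P+](c1ccccc1)(c1ccccc1)c1ccccc1.[I-]; iodine, II
Why: In this Stork–Zhao-type Wittig olefination the non-stabilised α-iodo ylide reacts under kinetic control through the cis-oxaphosphetane, so iodine should end up cis to C2′ (Z-iodide).

Step 12
Reactants: 16 (Z)-iodoalkene; 12 homoheptaprenyl pinacol boronate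
Product: 20 O-TIPS-plastochromanol-8, via alkenyllithium 17 (not isolated), via boronate complex 18 (not isolated), via β-iodoboronic ester 19 (not isolated)
Conditions: 16, t-BuLi (2 equiv), Et2O, −78 °C; 12, THF, −78 °C; I2, THF, −78 °C; NaOMe, MeOH, −78 °C → rt
Reagents that add atoms: none
Why: Iodine–lithium exchange gives the configurationally stable alkenyllithium 17 (lithium cis to C2′), which adds to the vacant boron orbital of 12 to give boronate complex 18; iodine attacks the electron-rich C3′=C4′ bond of 18, and the iodonium ion triggers a stereospecific 1,2-metallate shift in which C5′ moves from boron to C4′ anti to the C–I bond, giving 19. Methoxide then binds boron and sets off an anti-periplanar loss of boron and iodide, so anti addition plus anti elimination exchange boron for C5′ with net inversion of alkene geometry: boron cis to C2′ in 18 becomes C5′ trans to C2′ in 20, the required E alkene. The closest known reaction type is the Zweifel olefination of pinacol boronic esters with alkenyllithium reagents, which is established for primary alkyl boronates and for trisubstituted alkenes. No ring is closed and no lasting stereocentre is made; the two transient centres of 19 (C3′ and C4′) are fixed relative to each other by the anti addition and vanish in the elimination, while C2 is remote and untouched. The step needs iodine to choose one alkene among eight, which the anionic boronate secures because its alkenyl group is by far the most nucleophilic π-bond at −78 °C, and it needs migration of the alkyl group rather than a pinacol oxygen, which is the normal order of migratory aptitude. The TIPS ether should resist t-BuLi and the short exposure to methoxide.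

Step 13
Reactants: 20 O-TIPS-plastochromanol-8
Product: 21 (R)-plastochromanol-8
Conditions: TBAF, AcOH, THF, 0 °C, under argon
Reagents that add atoms: none
Why: Fluoride-induced desilylation of the aryl silyl ether, buffered with acetic acid to avoid an air-sensitive phenoxide, touches neither the polyene nor C2.

Compound list
1 | (2E,6E,10E)-geranylgeraniol | CC(C)=CCC/C(C)=C/CC/C(C)=C/CC/C(C)=C/CO | starting material
2 | (2E,6E,10E)-geranylgeranyl acetate | CC(C)=CCC/C(C)=C/CC/C(C)=C/CC/C(C)=C/COC(C)=O | intermediate
3 | (2E,6E,10E,14E)-16-hydroxy-3,7,11,15-tetramethylhexadeca-2,6,10,14-tetraen-1-yl acetate | OC/C(C)=C/CC/C(C)=C/CC/C(C)=C/CC/C(C)=C/COC(C)=O | intermediate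
4 | (2E,6E,10E,14E)-16-bromo-3,7,11,15-tetramethylhexadeca-2,6,10,14-tetraen-1-yl acetate | BrC/C(C)=C/CC/C(C)=C/CC/C(C)=C/CC/C(C)=C/COC(C)=O | intermediate
5 | (2E,6E)-farnesyl bromide | CC(C)=CCC/C(C)=C/CC/C(C)=C/CBr | starting material
6 | (2E,6E)-farnesyl phenyl sulfone | CC(C)=CCC/C(C)=C/CC/C(C)=C/CS(=O)(=O)c1ccccc1 | intermediate
7 | α-lithiated farnesyl phenyl sulfone | CC(C)=CCC/C(C)=C/CC/C(C)=C/C([Li])S(=O)(=O)c1ccccc1 | intermediate
8 | (2E,6E,10E,14E,18E,22E)-3,7,11,15,19,23,27-heptamethyl-17-(phenylsulfonyl)octacosa-2,6,10,14,18,22,26-heptaen-1-yl acetate, racemic at C17 | CC(C)=CCC/C(C)=C/CC/C(C)=C/C(C/C(C)=C/CC/C(C)=C/CC/C(C)=C/CC/C(C)=C/COC(C)=O)S(=O)(=O)c1ccccc1 | intermediate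
9 | lithium alkoxide of 17-(phenylsulfonyl)heptaprenol, racemic at C17 | CC(C)=CCC/C(C)=C/CC/C(C)=C/C(C/C(C)=C/CC/C(C)=C/CC/C(C)=C/CC/C(C)=C/CO[Li])S(=O)(=O)c1ccccc1 | intermediate
10 | (2E,6E,10E,14E,18E,22E)-heptaprenol | CC(C)=CCC/C(C)=C/CC/C(C)=C/CC/C(C)=C/CC/C(C)=C/CC/C(C)=C/CC/C(C)=C/CO | intermediate
11 | (2E,6E,10E,14E,18E,22E)-heptaprenyl bromide | CC(C)=CCC/C(C)=C/CC/C(C)=C/CC/C(C)=C/CC/C(C)=C/CC/C(C)=C/CC/C(C)=C/CBr | intermediate
12 | 2-[(3E,7E,11E,15E,19E,23E)-4,8,12,16,20,24,28-heptamethylnonacosa-3,7,11,15,19,23,27-heptaen-1-yl]-4,4,5,5-tetramethyl-1,3,2-dioxaborolane (homoheptaprenyl pinacol boronate) | CC(C)=CCC/C(C)=C/CC/C(C)=C/CC/C(C)=C/CC/C(C)=C/CC/C(C)=C/CC/C(C)=C/CCB1OC(C)(C)C(C)(C)O1 | intermediate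
13 | (R)-γ-tocotrienol | CC(C)=CCC/C(C)=C/CC/C(C)=C/CC[C@]1(C)CCc2cc(O)c(C)c(C)c2O1 | starting material
14 | (R)-γ-tocotrienol triisopropylsilyl ether | CC(C)=CCC/C(C)=C/CC/C(C)=C/CC[C@]1(C)CCc2cc(O[Si](C(C)C)(C(C)C)C(C)C)c(C)c(C)c2O1 | intermediate
15 | (S)-3-[2,7,8-trimethyl-6-(triisopropylsilyloxy)chroman-2-yl]propanal | O=CCC[C@]1(C)CCc2cc(O[Si](C(C)C)(C(C)C)C(C)C)c(C)c(C)c2O1 | intermediate
16 | (R)-2-[(3Z)-4-iodopent-3-en-1-yl]-2,7,8-trimethyl-6-(triisopropylsilyloxy)chroman | C/C(I)=C/CC[C@]1(C)CCc2cc(O[Si](C(C)C)(C(C)C)C(C)C)c(C)c(C)c2O1 | intermediate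
17 | alkenyllithium from 16, lithium cis to C2′ | C/C([Li])=C/CC[C@]1(C)CCc2cc(O[Si](C(C)C)(C(C)C)C(C)C)c(C)c(C)c2O1 | intermediate
18 | lithium alkenyl(homoheptaprenyl) pinacol boronate complex, boron cis to C2′ | [Li+].CC(C)=CCC/C(C)=C/CC/C(C)=C/CC/C(C)=C/CC/C(C)=C/CC/C(C)=C/CC/C(C)=C/CC[B-]1(OC(C)(C)C(C)(C)O1)/C(C)=C\CC[C@]2(C)CCc3cc(O[Si](C(C)C)(C(C)C)C(C)C)c(C)c(C)c3O2 | intermediate
19 | β-iodoboronic ester (3′-iodo, 4′-boryl); one of the two facial diastereomers is drawn, and the C3′/C4′ relative configuration is fixed by anti addition | CC(C)=CCC/C(C)=C/CC/C(C)=C/CC/C(C)=C/CC/C(C)=C/CC/C(C)=C/CC/C(C)=C/CC[C@](C)(B1OC(C)(C)C(C)(C)O1)[C@H](I)CC[C@]2(C)CCc3cc(O[Si](C(C)C)(C(C)C)C(C)C)c(C)c(C)c3O2 | intermediate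
20 | (R)-plastochromanol-8 triisopropylsilyl ether | CC(C)=CCC/C(C)=C/CC/C(C)=C/CC/C(C)=C/CC/C(C)=C/CC/C(C)=C/CC/C(C)=C/CC/C(C)=C/CC[C@]1(C)CCc2cc(O[Si](C(C)C)(C(C)C)C(C)C)c(C)c(C)c2O1 | intermediate
21 | (R)-plastochromanol-8 | CC(C)=CCC/C(C)=C/CC/C(C)=C/CC/C(C)=C/CC/C(C)=C/CC/C(C)=C/CC/C(C)=C/CC/C(C)=C/CC[C@]1(C)CCc2cc(O)c(C)c(C)c2O1 | target

Total step count: 13.
Longest linear sequence: 9 steps (1, 2, 3, 5, 6, 7, 8, 12, 13).

Steps most likely to fail

1. Step 12 (key step).
- Risk: capture of the α-methyl-substituted alkenyllithium by the boronate may be sluggish or incomplete. The iodination–elimination sequence may lose part of its stereospecificity. Iodine may also attack the polyene. Each of these would erode the E geometry at C3′=C4′.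
- Fallback: retentive palladium catalysis replaces the invertive boron chemistry and forms the same C4′–C5′ bond. It sets out from aldehyde 15 and boronate 12. Ramirez-type olefination of 15 (BrCCl3, PPh3, CH2Cl2) should give the 1,1-dichloroalkene F1. Boronate 12 is activated with t-BuLi (THF, −78 °C) to the tert-butyl boronate complex F2 and transmetallated with ZnCl2 to homoheptaprenylzinc chloride F3. A trans-selective Negishi monoalkylation of F1 with F3 (PdCl2(DPEphos), THF) should replace only the less hindered chlorine trans to C2′ and give the (Z)-chloroalkene F4. A second Negishi coupling with Me2Zn (Pd(Pt-Bu3)2) exchanges the remaining chlorine for methyl with retention and comes back to the route at 20.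

2. Step 8.
- Risk: the boryl carbanion may attack in the SN2′ sense. Free tert-butoxide may substitute the sensitive allylic bromide or eliminate it to a diene.
- Fallback: the CH2 is inserted by a 1,2-metallate shift on boron rather than by displacement of the bromide with a carbanion. It sets out from bromide 11. Palladium-catalysed borylation (B2pin2, Pd2(dba)3 cat., THF, 60 °C) should give the linear heptaprenyl pinacol boronate F5. Matteson homologation with LiCH2Cl (BrCH2Cl, n-BuLi, THF, −78 °C → rt) proceeds through the chloromethyl boronate complex F6, whose allyl group migrates to carbon with loss of chloride, and comes back to the route at 12.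

3. Step 10.
- Risk: oxidation may not stop at the three alkenes, so that the electron-rich silyloxychroman ring is degraded by ozone, or peroxidic intermediates are reduced incompletely.
- Fallback: an ozone-free, two-stage cleavage. It sets out from 14. Exhaustive Upjohn dihydroxylation (OsO4 cat., NMO, acetone–water) should give the hexaol F7 as a mixture of diastereomers. Glycol cleavage with NaIO4 (THF–water) comes back to the route at 15.

Further compounds
F1 | step 12 | (R)-2-(4,4-dichlorobut-3-en-1-yl)-2,7,8-trimethyl-6-(triisopropylsilyloxy)chroman | ClC(Cl)=CCC[C@]1(C)CCc2cc(O[Si](C(C)C)(C(C)C)C(C)C)c(C)c(C)c2O1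
F2 | step 12 | lithium tert-butyl(homoheptaprenyl) pinacol boronate complex | [Li+].CC(C)=CCC/C(C)=C/CC/C(C)=C/CC/C(C)=C/CC/C(C)=C/CC/C(C)=C/CC/C(C)=C/CC[B-]1(C(C)(C)C)OC(C)(C)C(C)(C)O1
F3 | step 12 | homoheptaprenylzinc chloride | CC(C)=CCC/C(C)=C/CC/C(C)=C/CC/C(C)=C/CC/C(C)=C/CC/C(C)=C/CC/C(C)=C/CC[Zn]Cl
F4 | step 12 | (Z)-4′-chloro-4′-demethyl-plastochromanol-8 TIPS ether (chlorine cis to C2′) | CC(C)=CCC/C(C)=C/CC/C(C)=C/CC/C(C)=C/CC/C(C)=C/CC/C(C)=C/CC/C(C)=C/CC/C(Cl)=C/CC[C@]1(C)CCc2cc(O[Si](C(C)C)(C(C)C)C(C)C)c(C)c(C)c2O1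
F5 | step 8 | all-E-heptaprenyl pinacol boronate | CC(C)=CCC/C(C)=C/CC/C(C)=C/CC/C(C)=C/CC/C(C)=C/CC/C(C)=C/CC/C(C)=C/CB1OC(C)(C)C(C)(C)O1
F6 | step 8 | lithium chloromethyl(heptaprenyl) pinacol boronate complex | [Li+].CC(C)=CCC/C(C)=C/CC/C(C)=C/CC/C(C)=C/CC/C(C)=C/CC/C(C)=C/CC/C(C)=C/C[B-]1(CCl)OC(C)(C)C(C)(C)O1
F7 | step 10 | side-chain hexaol of 14 (mixture of diastereomers at the six new carbinol centres) | CC(C)(O)C(O)CCC(C)(O)C(O)CCC(C)(O)C(O)CC[C@]1(C)CCc2cc(O[Si](C(C)C)(C(C)C)C(C)C)c(C)c(C)c2O1
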